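Everything rests on cutting ring A of the target, the dihydrofuran O1–C2–C3–C3a–C7a, back to an aromatic acylphloroglucinol, one formaldehyde carbon (C3) and one acetonyl ylide carbon (C2). The key step exploits two features of ring A: C3 is an unsubstituted methylene on C3a, beside the oxygen-bearing C7a, and the C2 stereocentre carries an oxygenated carbon. An ortho-quinone methide made in the flask is captured by a cinchona ammonium ylide, which forms C3a–C3, C3–C2 and O1–C2 and sets C2 in one operation. The precursor is the unprotected methyl isobutyryl phloroglucinol with a single free ring carbon. Chelation-controlled Grignard addition and two dearomatising prenylations complete the target.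

Key step: step 3

Numbering: benzofuran numbering throughout (O1, C2, C3, C3a, C4 to C7, C7a); C2′ is the carbinol carbon of the side chain.

Assumption: the pseudoenantiomer of salt 6 (quinidine- or quinine-derived) that delivers (S) at C2 is the one used, and carbonate 18 is taken as a catalogue reagent.

Step 1
Reactants: 1 2-methylphloroglucinol; 2 isobutyryl chloride
Product: 3 2-methyl-1-(2,4,6-trihydroxy-3-methylphenyl)propan-1-one
Conditions: AlCl3 (3.5 equiv), PhNO2, 70 °C; ice/aq. HCl
Reagents that add atoms: none
Why: Friedel–Crafts C-acylation of a phloroglucinol, in which the two free ring positions of 1 are equivalent and the aluminium-chelated aryl ketone formed is deactivated towards a second acylation.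

Step 2
Reactants: 4 quinidine or quinine; 5 chloroacetone
Product: 6 N-(2-oxopropyl)quinidinium or -quininium chloride
Conditions: THF, 40 °C, 24 h; salt filtered, washed with Et2O
Reagents that add atoms: none
Why: Menshutkin quaternisation, in which the quinuclidine nitrogen is far more nucleophilic than the quinoline nitrogen or the C9 hydroxyl and displaces chloride from the activated α-chloroketone.

Step 3
Reactants: 3 2-methyl-1-(2,4,6-trihydroxy-3-methylphenyl)propan-1-one; 7 formaldehyde; 6 N-(2-oxopropyl)quinidinium or -quininium chloride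
Product: 12 1-[(2S)-4,6-dihydroxy-7-methyl-5-(2-methylpropanoyl)-2,3-dihydro-1-benzofuran-2-yl]ethan-1-one, via hydroxymethyl phenol 8 (not isolated), via ortho-quinone methide 9 (not isolated), via cinchona ammonium ylide 10 (not isolated), via ammonium phenoxide betaine 11 (not isolated)
Conditions: 6 (1.5 equiv, pseudoenantiomer chosen for (2S)-12), Cs2CO3 (3 equiv), CH2Cl2, 0 °C; 3 and 7 (37% aq., 1.2 equiv) in THF co-added over 6 h; pH 4 phosphate quench; 4 recovered by acid extraction
Reagents that add atoms: none
Why: Under Cs2CO3 the phenoxide of 3 is hydroxymethylated by 7 at its only free ring carbon (C3a–C3) and 8 loses hydroxide to give the ortho-quinone methide 9, whose exocyclic CH2 is attacked by the carbon of ylide 10 (C3–C2, with rearomatisation) to give betaine 11, after which the phenoxide next to the new side chain displaces the alkaloid from C2 (O1–C2). The closest known reaction type is the asymmetric [4+1] annulation of ortho-quinone methides generated in the flask with cinchona-derived ammonium ylides, which gives 2-acyl-2,3-dihydrobenzofurans, combined here with the familiar base-induced formaldehyde condensation of phloroglucinols. Ring A closes by a 5-exo-tet SN2 displacement with inversion at C2. The C2 configuration is controlled by the cinchona ammonium group, which shields one face of the enolate-like ylide carbon during C–C bond formation before the stereospecific invertive closure. The step needs closure through the oxygen on C7a and not through the one on C4, which is secured because the oxygen para to the acyl group is the most acidic and is not tied up in the hydrogen bond or cesium chelate with the ketone, the same preference that directs O-alkylation of such triols to that position. It also needs ylide capture to outrun diarylmethane formation and C2 to keep its configuration, which the slow co-addition of 3 and 7 into an excess of 10 (ketone-stabilised ammonium ylides add only reversibly to aldehydes), the low temperature and the buffered quench are meant to secure.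

Step 4
Reactants: 12 1-[(2S)-4,6-dihydroxy-7-methyl-5-(2-methylpropanoyl)-2,3-dihydro-1-benzofuran-2-yl]ethan-1-one; 13 5-bromo-2-methylpent-2-ene
Product: 15 1-{(2S)-4,6-dihydroxy-2-[(2S)-2-hydroxy-6-methylhept-5-en-2-yl]-7-methyl-2,3-dihydro-1-benzofuran-5-yl}-2-methylpropan-1-one, via 4-methylpent-3-enylmagnesium bromide 14 (not isolated)
Conditions: 13, Mg turnings, THF, 35 °C; this solution of 14 (3.5 equiv) added to 12, THF, −78 to −40 °C; aq. NH4Cl
Reagents that add atoms: none
Why: Chelation-controlled (Cram chelate) Grignard addition, in which two equivalents of 14 turn the phenols into magnesium phenoxides that switch off the aryl ketone as a vinylogous carboxylate, while magnesium bridging O1 and the acetyl oxygen directs the nucleophile to the carbonyl face syn to the C2 hydrogen and anti to C3, setting C2′ as (S) without disturbing C2.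

Step 5
Reactants: 15 1-{(2S)-4,6-dihydroxy-2-[(2S)-2-hydroxy-6-methylhept-5-en-2-yl]-7-methyl-2,3-dihydro-1-benzofuran-5-yl}-2-methylpropan-1-one; 16 prenyl bromide
Product: 17 (2S,7S)-4-hydroxy-2-[(2S)-2-hydroxy-6-methylhept-5-en-2-yl]-7-methyl-7-(3-methylbut-2-en-1-yl)-5-(2-methylpropanoyl)-2,3-dihydro-1-benzofuran-6(7H)-one
Conditions: NaOMe (2.2 equiv), MeOH, −10 °C; 16 (1.15 equiv), to 0 °C; aq. citric acid; chromatography to remove the C7 epimer
Reagents that add atoms: none
Why: Alkylative dearomatisation of a phloroglucinol dianion with an allylic bromide in a protic medium, as used to prenylate methyl-bearing ring carbons of acylphloroglucinols: hydrogen-bonded oxide oxygens favour C-alkylation, C5 is deactivated by its acyl group, C7 (ortho to the C6 oxide, para to the C4 oxide, carrying only a freely rotating methyl) should be preferred over the ring-fusion carbon C3a, whose alkylation would force ring A to give up its endocyclic double bond and must pass the C2 substituent, and the new (7S) centre arises from attack on the face remote from the C2 side chain, a modest 1,4-bias, so the C7 epimer is expected as a co-product and is removed at this stage.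

Step 6
Reactants: 17 (2S,7S)-4-hydroxy-2-[(2S)-2-hydroxy-6-methylhept-5-en-2-yl]-7-methyl-7-(3-methylbut-2-en-1-yl)-5-(2-methylpropanoyl)-2,3-dihydro-1-benzofuran-6(7H)-one; 18 tert-butyl 2-methylbut-3-en-2-yl carbonate
Product: 19 (2S,5R,7S)-2-[(2S)-2-hydroxy-6-methylhept-5-en-2-yl]-7-methyl-5,7-bis(3-methylbut-2-en-1-yl)-5-(2-methylpropanoyl)-2,3-dihydro-1-benzofuran-4,6(5H,7H)-dione
Conditions: Pd2(dba)3 (2.5 mol%), PPh3 (10 mol%), 18 (1.3 equiv), THF, 40 °C; chromatography
Reagents that add atoms: none
Why: Tsuji–Trost prenylation with loss of CO2 from the carbonate, in which zerovalent palladium ionises 18 to a π-(1,1-dimethylallyl)palladium cation and tert-butoxide that deprotonates the acidic triketone, the soft triketonate attacks the unsubstituted allyl terminus through C5 (any O-prenyl enol ether re-ionises and funnels to the C-alkylated product), and attack on the ring face carrying the small C7 methyl, anti to the C7 prenyl group, sets C5 as (R), with any C5 epimer removed by chromatography.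

Compound list
1 | 2-methylbenzene-1,3,5-triol (2-methylphloroglucinol) | Cc1c(O)cc(O)cc1O | starting material
2 | 2-methylpropanoyl chloride (isobutyryl chloride) | CC(C)C(=O)Cl | starting material
3 | 2-methyl-1-(2,4,6-trihydroxy-3-methylphenyl)propan-1-one | CC(C)C(=O)c1c(O)cc(O)c(C)c1O | intermediate
4 | quinidine or quinine (alkaloid stereochemistry not shown here or in 6, 10 and 11) | COC1=CC2=C(C=CN=C2C=C1)C(C3CC4CCN3CC4C=C)O | starting material
5 | 1-chloropropan-2-one (chloroacetone) | CC(=O)CCl | starting material
6 | N-(2-oxopropyl)quinidinium or -quininium chloride | COC1=CC2=C(C=CN=C2C=C1)C(C3CC4CC[N+]3(CC(C)=O)CC4C=C)O.[Cl-] | intermediate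
7 | formaldehyde | C=O | starting material
8 | 1-[2,4,6-trihydroxy-3-(hydroxymethyl)-5-methylphenyl]-2-methylpropan-1-one | CC(C)C(=O)c1c(O)c(CO)c(O)c(C)c1O | intermediate
9 | 3,5-dihydroxy-2-methyl-6-methylidene-4-(2-methylpropanoyl)cyclohexa-2,4-dien-1-one | C=C1C(=O)C(C)=C(O)C(C(=O)C(C)C)=C1O | intermediate
10 | N-(2-oxopropan-1-id-1-yl)quinidinium or -quininium (ammonium ylide) | COC1=CC2=C(C=CN=C2C=C1)C(C3CC4CC[N+]3([CH-]C(C)=O)CC4C=C)O | intermediate
11 | 3,5-dihydroxy-6-methyl-4-(2-methylpropanoyl)-2-[(2R)-3-oxo-2-(quinidinium- or quininium-N-yl)butyl]phenolate | COC1=CC2=C(C=CN=C2C=C1)C(C3CC4CC[N+]3([C@@H](C(C)=O)Cc5c(O)c(C(=O)C(C)C)c(O)c(C)c5[O-])CC4C=C)O | intermediate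
12 | 1-[(2S)-4,6-dihydroxy-7-methyl-5-(2-methylpropanoyl)-2,3-dihydro-1-benzofuran-2-yl]ethan-1-one | CC(=O)[C@@H]1Cc2c(O1)c(C)c(O)c(C(=O)C(C)C)c2O | intermediate
13 | 5-bromo-2-methylpent-2-ene | CC(C)=CCCBr | starting material
14 | 4-methylpent-3-enylmagnesium bromide | CC(C)=CCC[Mg]Br | intermediate
15 | 1-{(2S)-4,6-dihydroxy-2-[(2S)-2-hydroxy-6-methylhept-5-en-2-yl]-7-methyl-2,3-dihydro-1-benzofuran-5-yl}-2-methylpropan-1-one | CC(C)=CCC[C@](C)(O)[C@@H]1Cc2c(O1)c(C)c(O)c(C(=O)C(C)C)c2O | intermediate
16 | 1-bromo-3-methylbut-2-ene (prenyl bromide) | CC(C)=CCBr | starting material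
17 | (2S,7S)-4-hydroxy-2-[(2S)-2-hydroxy-6-methylhept-5-en-2-yl]-7-methyl-7-(3-methylbut-2-en-1-yl)-5-(2-methylpropanoyl)-2,3-dihydro-1-benzofuran-6(7H)-one | CC(C)=CCC[C@](C)(O)[C@@H]1CC2=C(O1)[C@](C)(CC=C(C)C)C(=O)C(C(=O)C(C)C)=C2O | intermediate
18 | tert-butyl 2-methylbut-3-en-2-yl carbonate | CC(C)(C)OC(=O)OC(C)(C)C=C | starting material
19 | (2S,5R,7S)-2-[(2S)-2-hydroxy-6-methylhept-5-en-2-yl]-7-methyl-5,7-bis(3-methylbut-2-en-1-yl)-5-(2-methylpropanoyl)-2,3-dihydro-1-benzofuran-4,6(5H,7H)-dione | CC(C)=CCC[C@](C)(O)[C@@H]1CC2=C(O1)[C@](C)(CC=C(C)C)C(=O)[C@](CC=C(C)C)(C(=O)C(C)C)C2=O | target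

Total step count: 6. Longest linear sequence: 5 steps (steps 1, 3, 4, 5 and 6); step 2 is a one-step side branch.

Steps most likely to fail

Step 3. Three processes threaten it: methylene bridging, in which unreacted phenoxide adds to the quinone methide faster than the ylide does; ring closure through the oxygen on C4; and base-induced loss of configuration at C2 if the reaction is slow. The fallback separates the formaldehyde condensation from the annulation. It sets out from 3, which with 7 and sodium 4-methylbenzenesulfinate in aqueous formic acid should give the bench-stable benzylic sulfone 2-methyl-1-{2,4,6-trihydroxy-3-methyl-5-[(4-methylbenzenesulfonyl)methyl]phenyl}propan-1-one F1, which is isolated. Treated with 6 and Cs2CO3 in CH2Cl2 at 0 °C, it should release 9 by sulfinate elimination with no free formaldehyde and no unsubstituted arene present. The same ylide capture and 5-exo-tet closure then return the route to 12.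

Step 5. Alkylation may go to the ring-fusion carbon C3a or to oxygen instead of C7, and the remote C2 substituent discriminates only weakly between the two faces of C7. The fallback sets out from 15 and replaces substrate control by a blocking group and a chiral catalyst. Silylation of the less hindered C4 hydroxyl (iPr3SiCl, imidazole, DMF) should give 1-{(2S)-6-hydroxy-2-[(2S)-2-hydroxy-6-methylhept-5-en-2-yl]-7-methyl-4-{[tri(propan-2-yl)silyl]oxy}-2,3-dihydro-1-benzofuran-5-yl}-2-methylpropan-1-one F2. A palladium-catalysed asymmetric allylic dearomatisation follows (Pd2(dba)3, the matched enantiomer of N,N′-(cyclohexane-1,2-diyl)bis[2-(diphenylphosphanyl)benzamide], 18, toluene). The single remaining phenoxide directs attack to its ortho carbon C7 and the ligand selects the face, giving (2S,7S)-2-[(2S)-2-hydroxy-6-methylhept-5-en-2-yl]-7-methyl-7-(3-methylbut-2-en-1-yl)-5-(2-methylpropanoyl)-4-{[tri(propan-2-yl)silyl]oxy}-2,3-dihydro-1-benzofuran-6(7H)-one F3. Bu4NF buffered with AcOH removes the silyl group and returns to 17.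

Step 6. Facial selectivity at C5 may be low because the C7 methyl and prenyl groups differ little in size, carbon alkylation of the highly stabilised triketonate may be slow, and the prenyl-palladium intermediate may be lost by β-hydride elimination. The fallback sets out from 17 and uses an unhindered allyl group under catalyst control. Allyl chloroformate and pyridine should convert the enol into (2S,7S)-2-[(2S)-2-hydroxy-6-methylhept-5-en-2-yl]-7-methyl-7-(3-methylbut-2-en-1-yl)-5-(2-methylpropanoyl)-6-oxo-2,3,6,7-tetrahydro-1-benzofuran-4-yl prop-2-en-1-yl carbonate F4; the site of O-acylation is immaterial because every isomer ionises to the same triketonate. Intramolecular decarboxylative asymmetric allylation (Pd2(dba)3, the matched enantiomer of the same chiral bisphosphine) should give (2S,5R,7S)-2-[(2S)-2-hydroxy-6-methylhept-5-en-2-yl]-7-methyl-7-(3-methylbut-2-en-1-yl)-5-(2-methylpropanoyl)-5-(prop-2-en-1-yl)-2,3-dihydro-1-benzofuran-4,6(5H,7H)-dione F5. Cross-metathesis with 2-methylbut-2-ene (second-generation Grubbs catalyst, CH2Cl2, 40 °C) converts the allyl into the prenyl group, the existing trisubstituted alkenes undergoing only degenerate exchange, and arrives at 19.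

Further compounds
F1 | step 3 | 2-methyl-1-{2,4,6-trihydroxy-3-methyl-5-[(4-methylbenzenesulfonyl)methyl]phenyl}propan-1-one | CC(C)C(=O)c1c(O)c(CS(=O)(=O)c2ccc(C)cc2)c(O)c(C)c1O
F2 | step 5 | 1-{(2S)-6-hydroxy-2-[(2S)-2-hydroxy-6-methylhept-5-en-2-yl]-7-methyl-4-{[tri(propan-2-yl)silyl]oxy}-2,3-dihydro-1-benzofuran-5-yl}-2-methylpropan-1-one | CC(C)=CCC[C@](C)(O)[C@@H]1Cc2c(O1)c(C)c(O)c(C(=O)C(C)C)c2O[Si](C(C)C)(C(C)C)C(C)C
F3 | step 5 | (2S,7S)-2-[(2S)-2-hydroxy-6-methylhept-5-en-2-yl]-7-methyl-7-(3-methylbut-2-en-1-yl)-5-(2-methylpropanoyl)-4-{[tri(propan-2-yl)silyl]oxy}-2,3-dihydro-1-benzofuran-6(7H)-one | CC(C)=CCC[C@](C)(O)[C@@H]1CC2=C(O1)[C@](C)(CC=C(C)C)C(=O)C(C(=O)C(C)C)=C2O[Si](C(C)C)(C(C)C)C(C)C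
F4 | step 6 | (2S,7S)-2-[(2S)-2-hydroxy-6-methylhept-5-en-2-yl]-7-methyl-7-(3-methylbut-2-en-1-yl)-5-(2-methylpropanoyl)-6-oxo-2,3,6,7-tetrahydro-1-benzofuran-4-yl prop-2-en-1-yl carbonate | CC(C)=CCC[C@](C)(O)[C@@H]1CC2=C(O1)[C@](C)(CC=C(C)C)C(=O)C(C(=O)C(C)C)=C2OC(=O)OCC=C
F5 | step 6 | (2S,5R,7S)-2-[(2S)-2-hydroxy-6-methylhept-5-en-2-yl]-7-methyl-7-(3-methylbut-2-en-1-yl)-5-(2-methylpropanoyl)-5-(prop-2-en-1-yl)-2,3-dihydro-1-benzofuran-4,6(5H,7H)-dione | CC(C)=CCC[C@](C)(O)[C@@H]1CC2=C(O1)[C@](C)(CC=C(C)C)C(=O)[C@](CC=C)(C(=O)C(C)C)C2=O
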